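## The problem

1. The target is a bisabolane-type triester: a cyclohexane (ring carbons C1–C6, methyl on C3) joined by the single bond C6–C7 to the chain C7(=C14H2)–C8–C9–C10–C11Me2. No ring fusion has to be made, but the ring holds five contiguous stereocentres (C1, C2, C3, C4, C6) and the chain two more (C8, C10).
2. With the ring face of the C6 side chain called α and the other face β, the ester oxygen on C1 is β (trans to the chain), the ester oxygen on C2 is α, and the C3/C4 oxirane is α, cis to the C2 oxygen.
3. C6 can steer a reagent to the β face at C1 and can fix the face of hydride addition to a ring carbonyl 1,3 to it. A free hydroxyl on C4 or C2 can deliver an epoxide to its own face. C8 and C10 lie beyond the sp2 carbon C7, out of reach of the ring, and need reagent control.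
4. The three angelates are the most fragile groups: the (Z)-2-methylbut-2-enoate isomerises to the tiglate with base, nucleophiles or long heating and would not survive hydride, hydrazine, alkaline peroxide or amide bases. All three must therefore go on last, onto hindered secondary hydroxyls.
5. Both oxiranes are acid-sensitive, and a free C8 hydroxyl can open the C10/C11 oxirane to a tetrahydrofuran. Once the ring is unsaturated, C6–H is doubly allylic and prone to double-bond migration.
6. The feature that invites the key step is the unbroken oxygenated array C1–C4, whose ends C1 and C4 are 1,4-related with C5 a plain methylene. A C1=C2–C3(Me)=C4 diene can take up O2 at C1 and C4 in one step, and the O–O bond then serves to move oxidation around the ring.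
7. That diene is the reduced cross-conjugated dienol derivative of a carvone-type enone, so the ring, the C3 methyl and the C6 configuration can be bought.

## Retrosynthesis

**20 to 19.** The three acyl C–O bonds of target 20 are cut first, giving diepoxy triol 19. Any earlier acylation would expose an angelate to base, hydride or hydrazine. The precursor loses fifteen carbons and all Z-alkenes. The forward step must acylate three hindered hydroxyls without Z-to-E isomerisation and without acid.

**19 to 18 to 17.** The two O–Si bonds of 18 are cut, then the two C–O bonds of the ring oxirane, leading to allylic alcohol 17 (C2 α-hydroxyl, C3=C4, C1 β-silyloxy). Cutting here uses the C2 hydroxyl as the internal director for the α face. An undirected epoxidation would have to discriminate C3=C4 from C7=C14 and would be governed by the C1 silyl ether alone. The forward step needs syn delivery to C3=C4 only.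

**17 to 16 to 15 to 14 to 13.** The C2 carbinol with C3=C4 in 17 is the Wharton transposition product of epoxy ketone 16 (C4 ketone, α-oxirane at C2/C3), so the C4–H and the C3=C4 π bond are cut back to C4=O and the oxirane.
- The one-step route from enone 13 to 16 with alkaline peroxide is not used. In the half-chair of 13 with the C6 and C1 substituents equatorial, the hydroperoxide anion should add axially to C2 from the β face, trans to the C6 chain as in carvone, and place the oxirane on the wrong face.
- Instead the oxirane in 16 is traced to epoxy alcohol 15, whose C–O bonds come from allylic alcohol 14, whose C4–H comes from 13.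
- Axial hydride addition makes the C4 hydroxyl α, and this hydroxyl carries the peroxide to the α face. This costs two steps but replaces an uncertain face preference by two predictable ones.

**13 to 11.** The C4 carbonyl and C1 hydroxyl of hydroxy enone 12, silylated as 13, are the two halves of the O–O bond of endoperoxide 11. This cut removes no carbon but turns two stereocentres and a differentiated 1,4-dioxygen pattern into one symmetrical functional group. The forward base-induced cleavage must take the bridgehead hydrogen at C4 and not the one at C1.

**11 to 10.** The C1–O and C4–O bonds are cut together, giving diene 10 and O2. This is the simplest possible source of the C1 oxygen, and it is preferred to stepwise oxidation of the enone because it reaches C4 and thereby opens the transposition path to C2. The precursor has a single ring stereocentre. The forward reaction must be β-face selective and must win over ene reactions.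

**10 to 9 to 7.** The C2–H bond of 10 is cut to the C2–O bond of dienyl triflate 9, which comes from epoxy enone 7 by way of its kinetic dienolate 8. Elimination routes from an allylic alcohol would give mixtures of diene isomers; the enol triflate fixes both double bonds. The forward steps must tolerate the oxirane and must not isomerise the diene.

**7 to 6 to 5 to 4.** The two C–O bonds of the chain oxirane are cut to the C10=C11 alkene of 6. This must precede the photooxygenation, since a trisubstituted alkene would itself react with singlet oxygen. The isopropylidene end of 6 is cut by cross-metathesis to the allyl group of 5, and the O–Si bond to alcohol 4. Each step leaves the enone untouched, and the epoxidation is under catalyst control.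

**4 to 3 to 2 to 1.** The C8–C9 bond is cut to enal 3 and an allyl nucleophile. This sets C8 by a reagent-controlled allylboration on an aldehyde, where a C7–C8 cut would need a vinyl metal made in the presence of the enone. The aldehyde oxygen of 3 replaces the chlorine of 2, and the C–Cl bond of 2 goes back to the isopropenyl methyl of (R)-carvone 1, which supplies ring, methyl and C6.

## Roads not taken

**Alternative 1:** The cut is the ring bond C5–C6.
- Forward key step: δ-lactone A1 has C7 as the lactone carbonyl and C3 as a quaternary carbinol carbon bearing methyl and vinyl (C4=C5). It is converted into its silyl ketene acetal, and an Ireland–Claisen shift through the boat imposed by the lactone ring contracts it to cyclohexenecarboxylic acid A2, with C3=C4 in place and C7 as a carboxyl on C6.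
- Merits: the rearrangement is stereospecific. The C6 configuration follows from the lactone stereocentres and not from a face preference, and the alkene arrives exactly where a C2 hydroxyl can later direct the epoxidation, so no redox transposition is needed.
- Weak points: C7 is delivered at the carboxyl oxidation level, whereas the target needs it as the sp2 carbon of a 1,1-disubstituted alkene bearing the C8 carbinol. All of C8–C11 and C14 must therefore be added afterwards through an epimerisable C6 acyl compound. A1 also needs its own enantioselective synthesis of a quaternary carbinol centre next to a diol, and that centre is destroyed in the key step.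
- Comparison: this road is better in stereochemical certainty at C1, C2 and C6 and is shorter from ring closure to the oxygenated ring. The chosen plan sets against this a purchased ring and C6 centre and a chain that is finished on a robust enone before any ring oxygen exists.

**Alternative 2:** The cut is the ring bond C3–C4 together with the C4–O bond of the oxirane.
- Forward key step: sulfonium salt A3 (primary diphenylsulfonium at C4, methyl ketone at C3) is deprotonated. The ylide adds to the ketone and the betaine closes to epoxycyclohexane A4 with loss of diphenyl sulfide, an intramolecular Corey–Chaykovsky reaction.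
- Merits: ring and oxirane form in one late step. A4 is three operations from the target (chain epoxidation, desilylation, acylation), and no sacrificial oxygen is needed.
- Weak points: A3 carries C6, C1, C2 and C8 on an open chain, so four centres need acyclic stereocontrol. The ketone has an α-hydrogen at C2 with a β-silyloxy group at C1, so enolisation and β-elimination compete with formation of the unstabilised ylide. The step must also set C3 and C4 together with no ring to bias the ketone face.
- Comparison: after its key step this road is shorter and more convergent than the chosen plan. The chosen plan sets each ring centre on a conformationally defined ring by a separate, understood directing effect and avoids the long open-chain precursor.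

**Alternative 3:** The cut is the ring bond C2–C3.
- Forward key step: iodo aldehyde A5 is treated with CrCl2 and catalytic NiCl2. The (Z)-alkenylchromium species adds to the C2 aldehyde in a Nozaki–Hiyama–Kishi closure, giving cyclohexenol A6.
- Merits: the coupling is mild and highly chemoselective. A6 is the analogue of 17 lacking only the chain oxirane, so this road reaches in one step the point that the chosen plan reaches eight steps after its key step, with no sacrificial C4 oxygen.
- Weak points: A5 needs the C6/C1 relationship, C8 and a (Z)-trisubstituted alkenyl iodide built by acyclic methods. Its α-silyloxy aldehyde can epimerise, the configuration at C2 is not assured in the closure (it could be corrected by oxidation and Luche reduction), and chromium is used in excess.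
- Comparison: the endgame of this road is clearly better. The chosen plan sets against this the start from carvone, which gives ring and C6 for nothing, and a chain built by three reagent-controlled steps on a stable enone. The open-chain precursor A5 would cost about as many steps as the whole first half of the chosen route, with less certain stereocontrol.

Key step: step 9

**Remarks**
- Numbering: ring C1–C6 as in the target (C1 and C2 oxygenated, methyl on C3, side chain on C6); chain C7(=C14H2)–C8–C9–C10–C11Me2. α is the ring face of the C6 side chain, β the opposite face. Descriptors marked "route numbering" use these locants.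
- Assumption on the allylboration: (−)-B-allyldiisopinocampheylborane, the antipode made from (+)-α-pinene, is taken to add to the Si face of aldehyde 3. If the opposite sense applies, the (+)-reagent is used.

## Route

Step 1
Reactants: 1 (R)-carvone
Product: 2 (5R)-5-(3-chloroprop-1-en-2-yl)-2-methylcyclohex-2-en-1-one
Conditions: Ca(OCl)2, solid CO2, CH2Cl2/H2O, 0 °C to rt
Reagents that add atoms: calcium hypochlorite, [Ca+2].[O-]Cl.[O-]Cl
Why: Hypochlorous acid released by CO2 chlorinates the electron-rich 1,1-disubstituted alkene in an ene-type allylic chlorination with double-bond shift, which for an isopropenyl group regenerates a 2-substituted allyl chloride; the conjugated ring alkene is deactivated and C6 is not touched.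

Step 2
Reactants: 2 (5R)-5-(3-chloroprop-1-en-2-yl)-2-methylcyclohex-2-en-1-one
Product: 3 2-[(1R)-4-methyl-5-oxocyclohex-3-en-1-yl]prop-2-enal
Conditions: N-methylmorpholine N-oxide, NaI (cat.), 4 Å MS, MeCN, rt
Reagents that add atoms: N-methylmorpholine N-oxide, C[N+]1([O-])CCOCC1
Why: Ganem-type (Kornblum-like) oxidation: the N-oxide oxygen displaces the allylic halide (iodide formed in situ) and the alkoxyammonium salt collapses with loss of N-methylmorpholine to the 2-substituted acrolein; the medium is only weakly basic, which should spare the allylic C6–H.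

Step 3
Reactants: 3 2-[(1R)-4-methyl-5-oxocyclohex-3-en-1-yl]prop-2-enal
Product: 4 (5R)-5-[(3S)-3-hydroxyhexa-1,5-dien-2-yl]-2-methylcyclohex-2-en-1-one
Conditions: (−)-Ipc2BOMe, allylMgBr, Et2O, 0 °C to rt; then 3, −78 °C; then HOCH2CH2NH2, rt
Reagents that add atoms: (−)-B-allyldiisopinocampheylborane (made in the flask from (−)-B-methoxydiisopinocampheylborane and allylmagnesium bromide), C=CCB([C@@H]1C[C@@H]2C[C@H]([C@H]1C)C2(C)C)[C@@H]1C[C@@H]2C[C@H]([C@H]1C)C2(C)C
Why: Brown allylboration through a closed chair transition state; the pinene-derived ligands direct allyl to the Si face of the aldehyde, which sets C8 as S under reagent control, and the aldehyde reacts far faster than the ring ketone at −78 °C. The amino alcohol work-up replaces alkaline peroxide, which would epoxidise the enone.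

Step 4
Reactants: 4 (5R)-5-[(3S)-3-hydroxyhexa-1,5-dien-2-yl]-2-methylcyclohex-2-en-1-one
Product: 5 (5R)-5-[(3S)-3-(tert-butyldimethylsilyloxy)hexa-1,5-dien-2-yl]-2-methylcyclohex-2-en-1-one
Conditions: TBSCl, imidazole, DMF, rt
Reagents that add atoms: tert-butyldimethylsilyl chloride, CC(C)(C)[Si](C)(C)Cl
Why: Standard silylation of a secondary allylic alcohol; the ether masks the C8 hydroxyl against enolate chemistry and against hydroxyl-directed oxidation of C7=C14 later, and it enlarges the C6 substituent for the key step.

Step 5
Reactants: 5 (5R)-5-[(3S)-3-(tert-butyldimethylsilyloxy)hexa-1,5-dien-2-yl]-2-methylcyclohex-2-en-1-one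
Product: 6 (5R)-5-[(3S)-3-(tert-butyldimethylsilyloxy)-6-methylhepta-1,5-dien-2-yl]-2-methylcyclohex-2-en-1-one
Conditions: RuCl2(=CHPh)(PCy3)(H2IMes) (second-generation Grubbs catalyst, 5 mol %), 2-methylbut-2-ene/CH2Cl2, 40 °C
Reagents that add atoms: 2-methylbut-2-ene, CC=C(C)C
Why: Olefin cross-metathesis of the monosubstituted alkene with excess 2-methylbut-2-ene caps the chain as the trisubstituted C10=C11 alkene with release of propene; the 1,1-disubstituted C7=C14 alkene and the conjugated ring alkene are too hindered or too electron-poor to enter the catalytic cycle.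

Step 6
Reactants: 6 (5R)-5-[(3S)-3-(tert-butyldimethylsilyloxy)-6-methylhepta-1,5-dien-2-yl]-2-methylcyclohex-2-en-1-one
Product: 7 (5R)-5-{(3S)-3-(tert-butyldimethylsilyloxy)-4-[(2R)-3,3-dimethyloxiran-2-yl]but-1-en-2-yl}-2-methylcyclohex-2-en-1-one
Conditions: D-fructose-derived Shi ketone (0.3 equiv), KHSO5 (Oxone), K2CO3, Bu4NHSO4, MeCN/CH2(OMe)2, aq. Na2B4O7 buffer, 0 °C
Reagents that add atoms: potassium peroxymonosulfate, [K+].[O-]S(=O)(=O)OO
Why: Shi asymmetric epoxidation: the chiral dioxirane generated from the ketone transfers oxygen to the electron-rich trisubstituted alkene through a spiro transition state and should give the 10R oxirane under catalyst control; the enone alkene and the hindered 1,1-disubstituted alkene react much more slowly.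

Step 7
Reactants: 7 (5R)-5-{(3S)-3-(tert-butyldimethylsilyloxy)-4-[(2R)-3,3-dimethyloxiran-2-yl]but-1-en-2-yl}-2-methylcyclohex-2-en-1-one
Product: 9 dienyl triflate with C1=C2(OTf)–C3(Me)=C4 and unchanged side chain (6R,8S,10R in route numbering), via potassium dienolate 8 (not isolated)
Conditions: KN(SiMe3)2, THF, −78 °C; then PhNTf2, −78 to 0 °C
Reagents that add atoms: N-phenylbis(trifluoromethanesulfonimide), O=S(=O)(N(c1ccccc1)S(=O)(=O)C(F)(F)F)C(F)(F)F
Why: Kinetic deprotonation of the enone at the α′ methylene C1 gives the cross-conjugated dienolate, which is sulfonylated on oxygen; this enol triflate formation fixes the diene as C1=C2–C3(Me)=C4, and the oxirane and silyl ether are inert at −78 °C.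

Step 8
Reactants: 9 dienyl triflate with C1=C2(OTf)–C3(Me)=C4
Product: 10 (5R)-5-{(3S)-3-(tert-butyldimethylsilyloxy)-4-[(2R)-3,3-dimethyloxiran-2-yl]but-1-en-2-yl}-2-methylcyclohexa-1,3-diene (the C1=C2–C3(Me)=C4 diene of route numbering)
Conditions: Pd(PPh3)4 (5 mol %), HCO2H, n-Bu3N, DMF, 50 °C
Reagents that add atoms: none
Why: Palladium-catalysed formate reduction of an enol triflate: oxidative addition of zerovalent palladium into the C–OTf bond, exchange with formate, loss of CO2 and C–H reductive elimination; no stereocentre is formed and the buffered medium leaves oxirane and silyl ether alone.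

Step 9
Reactants: 10 (5R)-5-{(3S)-3-(tert-butyldimethylsilyloxy)-4-[(2R)-3,3-dimethyloxiran-2-yl]but-1-en-2-yl}-2-methylcyclohexa-1,3-diene
Product: 11 endoperoxide with the O–O bridge from C1 to C4 on the β face and C2=C3(Me) (2,3-dioxabicyclo[2.2.2]oct-5-ene; 1R,4R,6S,8S,10R in route numbering)
Conditions: O2, tetraphenylporphyrin (cat.), visible light, CH2Cl2, −78 °C
Reagents that add atoms: dioxygen, O=O
Why: Energy transfer from triplet tetraphenylporphyrin converts O2 into singlet oxygen, which adds suprafacially across C1 and C4 of the ring-locked s-cis diene in a concerted [4+2] cycloaddition, forming the C1–O and C4–O bonds at once. The closest known reaction type is the dye-sensitised photooxygenation of 5-substituted 2-methylcyclohexa-1,3-dienes of the α-phellandrene type to 2,3-dioxabicyclo[2.2.2]oct-5-enes. The one ring closed is the six-membered 1,2-dioxane (C1–O–O–C4–C3=C2), closed by cycloaddition, so both new bonds lie on one face and the bridge is necessarily cis. C1 and C4 are the new stereocentres; both are controlled by the resident C6 centre, whose α-branched side chain shields the α face next to the C1 terminus so that O2 should enter from the β face, and suprafaciality ties C4 to C1. Three selectivities are needed: β over α face, [4+2] over the ene mode, and the diene over the other π bonds. The first rests on the size of the C6 substituent, enlarged by the C8 silyl ether, and on the low temperature; the second on the cisoid geometry of the cyclic diene; the third on C7=C14 being a poorly nucleophilic 1,1-disubstituted alkene and C10=C11 being already an oxirane. Because the dienophile is small, the face selectivity is the point on which the step depends.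

Step 10
Reactants: 11 endoperoxide with the O–O bridge from C1 to C4 on the β face
Product: 13 C1 β-silyloxy C4 enone (C4=O, C2=C3(Me); 1R,6S,8S,10R in route numbering), via hydroxy enone 12 (not isolated)
Conditions: Et3N, CH2Cl2, 0 °C to rt; then TBSCl, imidazole, DMAP (cat.), rt
Reagents that add atoms: tert-butyldimethylsilyl chloride, CC(C)(C)[Si](C)(C)Cl
Why: Kornblum–DeLaMare rearrangement: the amine removes the bridgehead hydrogen at C4, which sits next to the C5 methylene and away from the C6 substituent, and the O–O bond breaks to the C4 enone and the C1 alkoxide with C1 unchanged. Silylating 12 in the same flask forestalls its base-induced isomerisation to a 1,4-diketone.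

Step 11
Reactants: 13 C1 β-silyloxy C4 enone
Product: 14 C4 α-allylic alcohol (C2=C3(Me), C1 β-silyloxy; 1R,4S,6S,8S,10R in route numbering)
Conditions: NaBH4, CeCl3·7H2O, MeOH, −78 to −20 °C
Reagents that add atoms: none
Why: Luche 1,2-reduction: in the half-chair with the C6 and C1 substituents equatorial, hydride adds axially from the β face, so the new C4 hydroxyl is equatorial and α, cis to the C6 chain, as in the reduction of carvone to cis-carveol.

Step 12
Reactants: 14 C4 α-allylic alcohol
Product: 15 C2/C3 α-epoxy C4 α-alcohol (1S,2R,3S,4S,6S,8S,10R in route numbering)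
Conditions: VO(acac)2 (cat.), t-BuOOH, CH2Cl2, 0 °C to rt
Reagents that add atoms: tert-butyl hydroperoxide, CC(C)(C)OO
Why: Vanadium-catalysed hydroxyl-directed epoxidation: the peroxide is delivered from the vanadate ester of the C4 hydroxyl to the α face of C2=C3, which is also the face anti to the C1 silyl ether; C7=C14 has no free allylic hydroxyl and stays intact.

Step 13
Reactants: 15 C2/C3 α-epoxy C4 α-alcohol
Product: 16 C2/C3 α-epoxy C4 ketone (1S,2R,3R,6S,8S,10R in route numbering)
Conditions: Dess–Martin periodinane, NaHCO3, CH2Cl2, 0 °C to rt
Reagents that add atoms: none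
Why: Buffered Dess–Martin oxidation of a secondary alcohol to the ketone under non-acidic conditions that spare both oxiranes; the oxirane carbon C3 is quaternary, so it cannot epimerise.

Step 14
Reactants: 16 C2/C3 α-epoxy C4 ketone
Product: 17 C2 α-allylic alcohol with C3(Me)=C4 and C1 β-silyloxy (1S,2S,6S,8S,10R in route numbering)
Conditions: N2H4·H2O, AcOH (cat.), MeOH, 0 °C to rt
Reagents that add atoms: none
Why: Wharton transposition: condensation with hydrazine at C4, opening of the oxirane by the C=N–NH2 unit and loss of N2 give the C3=C4 alkene; the C2–O bond is never broken, so the α configuration at C2 is that of the oxirane.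

Step 15
Reactants: 17 C2 α-allylic alcohol with C3(Me)=C4
Product: 18 C3/C4 α-epoxy C2 α-alcohol with C1 β-silyloxy (1S,2R,3R,4S,6S,8S,10R in route numbering)
Conditions: VO(acac)2 (cat.), t-BuOOH, CH2Cl2, 0 °C to rt
Reagents that add atoms: tert-butyl hydroperoxide, CC(C)(C)OO
Why: Second vanadium-catalysed directed epoxidation: the C2 hydroxyl delivers oxygen to the α face of C3=C4, which sets C3 and C4 cis to the C2 oxygen; the silylated hydroxyls cannot direct and C7=C14 is not attacked.

Step 16
Reactants: 18 C3/C4 α-epoxy C2 α-alcohol with C1 β-silyloxy
Product: 19 diepoxy triol with free hydroxyls at C1 (β), C2 (α) and C8 (1S,2R,3R,4S,6S,8S,10R in route numbering)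
Conditions: Bu4NF, AcOH (buffer), THF, 0 °C to rt
Reagents that add atoms: none
Why: Fluoride-induced cleavage of both silyl ethers under buffered, non-acidic conditions; the ring epoxy alcohol is cis and cannot undergo Payne rearrangement, and base-induced attack of the C8 alkoxide on the chain oxirane is slow when the fluoride is buffered.

Step 17
Reactants: 19 diepoxy triol with free hydroxyls at C1, C2 and C8
Product: 20 target tris-angelate (1S,2R,3S,4S,6S,8S,10R in route numbering)
Conditions: angelic acid, 2,4,6-trichlorobenzoyl chloride, Et3N, toluene, rt; then 19, toluene, 75 °C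
Reagents that add atoms: angelic acid, C/C=C(/C)C(=O)O
Why: Yamaguchi-type esterification through the preformed mixed anhydride without a nucleophilic catalyst; the conjugate addition–elimination pathway that turns angelates into tiglates is thereby avoided, and the hindered aroyl carbonyl directs each alcohol to the angeloyl carbonyl.

## Compound list

1 | (R)-carvone, (5R)-2-methyl-5-(prop-1-en-2-yl)cyclohex-2-en-1-one | CC1=CC[C@H](CC1=O)C(C)=C | starting material
2 | (5R)-5-(3-chloroprop-1-en-2-yl)-2-methylcyclohex-2-en-1-one | C=C(CCl)[C@@H]1CC=C(C)C(=O)C1 | intermediate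
3 | 2-[(1R)-4-methyl-5-oxocyclohex-3-en-1-yl]prop-2-enal | C=C(C=O)[C@@H]1CC=C(C)C(=O)C1 | intermediate
4 | (5R)-5-[(3S)-3-hydroxyhexa-1,5-dien-2-yl]-2-methylcyclohex-2-en-1-one | C=C([C@H](CC=C)O)[C@@H]1CC=C(C)C(=O)C1 | intermediate
5 | (5R)-5-[(3S)-3-(tert-butyldimethylsilyloxy)hexa-1,5-dien-2-yl]-2-methylcyclohex-2-en-1-one | C=C([C@H](CC=C)O[Si](C)(C)C(C)(C)C)[C@@H]1CC=C(C)C(=O)C1 | intermediate
6 | (5R)-5-[(3S)-3-(tert-butyldimethylsilyloxy)-6-methylhepta-1,5-dien-2-yl]-2-methylcyclohex-2-en-1-one | C=C([C@H](CC=C(C)C)O[Si](C)(C)C(C)(C)C)[C@@H]1CC=C(C)C(=O)C1 | intermediate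
7 | (5R)-5-{(3S)-3-(tert-butyldimethylsilyloxy)-4-[(2R)-3,3-dimethyloxiran-2-yl]but-1-en-2-yl}-2-methylcyclohex-2-en-1-one | C=C([C@H](C[C@H]1OC1(C)C)O[Si](C)(C)C(C)(C)C)[C@@H]1CC=C(C)C(=O)C1 | intermediate
8 | potassium cross-conjugated dienolate of 7 (C1=C2(O−)–C3(Me)=C4; 6R,8S,10R) | C=C([C@H](C[C@H]1OC1(C)C)O[Si](C)(C)C(C)(C)C)[C@@H]1CC=C(C)C([O-])=C1.[K+] | intermediate
9 | dienyl triflate, C1=C2(OTf)–C3(Me)=C4 (6R,8S,10R) | C=C([C@H](C[C@H]1OC1(C)C)O[Si](C)(C)C(C)(C)C)[C@@H]1CC=C(C)C(OS(=O)(=O)C(F)(F)F)=C1 | intermediate
10 | (5R)-5-{(3S)-3-(tert-butyldimethylsilyloxy)-4-[(2R)-3,3-dimethyloxiran-2-yl]but-1-en-2-yl}-2-methylcyclohexa-1,3-diene | C=C([C@H](C[C@H]1OC1(C)C)O[Si](C)(C)C(C)(C)C)[C@@H]1CC=C(C)C=C1 | intermediate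
11 | endoperoxide, β-face O–O bridge C1 to C4, C2=C3(Me) (1R,4R,6S,8S,10R) | C=C([C@H](C[C@H]1OC1(C)C)O[Si](C)(C)C(C)(C)C)[C@@H]1C[C@H]2OO[C@@H]1C=C2C | intermediate
12 | hydroxy enone, C4=O, C2=C3(Me), C1 β-OH (1R,6S,8S,10R) | C=C([C@H](C[C@H]1OC1(C)C)O[Si](C)(C)C(C)(C)C)[C@@H]1CC(=O)C(C)=C[C@H]1O | intermediate
13 | C1 β-silyloxy C4 enone (1R,6S,8S,10R) | C=C([C@H](C[C@H]1OC1(C)C)O[Si](C)(C)C(C)(C)C)[C@@H]1CC(=O)C(C)=C[C@H]1O[Si](C)(C)C(C)(C)C | intermediate
14 | C4 α-allylic alcohol, C2=C3(Me), C1 β-silyloxy (1R,4S,6S,8S,10R) | C=C([C@H](C[C@H]1OC1(C)C)O[Si](C)(C)C(C)(C)C)[C@@H]1C[C@H](O)C(C)=C[C@H]1O[Si](C)(C)C(C)(C)C | intermediate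
15 | C2/C3 α-epoxy C4 α-alcohol (1S,2R,3S,4S,6S,8S,10R) | C=C([C@H](C[C@H]1OC1(C)C)O[Si](C)(C)C(C)(C)C)[C@@H]1C[C@H](O)[C@]2(C)O[C@@H]2[C@H]1O[Si](C)(C)C(C)(C)C | intermediate
16 | C2/C3 α-epoxy C4 ketone (1S,2R,3R,6S,8S,10R) | C=C([C@H](C[C@H]1OC1(C)C)O[Si](C)(C)C(C)(C)C)[C@@H]1CC(=O)[C@]2(C)O[C@@H]2[C@H]1O[Si](C)(C)C(C)(C)C | intermediate
17 | C2 α-allylic alcohol, C3(Me)=C4, C1 β-silyloxy (1S,2S,6S,8S,10R) | C=C([C@H](C[C@H]1OC1(C)C)O[Si](C)(C)C(C)(C)C)[C@@H]1CC=C(C)[C@H](O)[C@H]1O[Si](C)(C)C(C)(C)C | intermediate
18 | C3/C4 α-epoxy C2 α-alcohol, C1 β-silyloxy (1S,2R,3R,4S,6S,8S,10R) | C=C([C@H](C[C@H]1OC1(C)C)O[Si](C)(C)C(C)(C)C)[C@@H]1C[C@@H]2O[C@]2(C)[C@H](O)[C@H]1O[Si](C)(C)C(C)(C)C | intermediate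
19 | diepoxy triol, OH at C1 (β), C2 (α), C8 (1S,2R,3R,4S,6S,8S,10R) | C=C([C@H](C[C@H]1OC1(C)C)O)[C@@H]1C[C@@H]2O[C@]2(C)[C@H](O)[C@H]1O | intermediate
20 | target, tris-angelate CNP0258231.3 (1S,2R,3S,4S,6S,8S,10R) | C=C([C@H](C[C@H]1OC1(C)C)OC(=O)/C(C)=C\C)[C@@H]1C[C@@H]2O[C@]2(C)[C@H](OC(=O)/C(C)=C\C)[C@H]1OC(=O)/C(C)=C\C | target

## Step count and least certain steps

Total step count: 17. Longest linear sequence: 17 steps, from (R)-carvone 1 to 20.

**Step 9 (key step).** The likely failure is poor facial selectivity. Singlet oxygen is a small dienophile, and the C6 substituent shields little when it sits pseudo-equatorial. Ene-type hydroperoxidation at the C3 methyl or C5 methylene and aromatisation of the diene are lesser risks. The fallback gives up the endoperoxide and sets out from 7. Its potassium dienolate 8 is hydroxylated at C1 with 2-(phenylsulfonyl)-3-phenyloxaziridine, anti to the C6 chain, to give α′-hydroxy enone F1. Silylation (TBSCl, imidazole) gives silyl ether F2. Luche reduction of the C2 ketone, with axial hydride delivery placing the hydroxyl equatorial and α, returns to the route at 17.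

**Step 10.** The likely failure is loss of regiocontrol in the proton abstraction (C1–H in place of C4–H), together with isomerisation of the γ-hydroxy enone to a 1,4-diketone before it is trapped. The fallback sets out from 11. Reductive O–O cleavage with thiourea in MeOH gives cis-enediol F3. Its less hindered C4 carbinol is oxidised with the bulky oxoammonium system TEMPO/PhI(OAc)2 to 12, which is silylated as before to rejoin at 13.

**Step 17.** The likely failure is Z-to-E isomerisation to tiglate during slow acylation of three hindered hydroxyls, two of them vicinal. Incomplete acylation and cyclisation of the free C8 hydroxyl onto the C10/C11 oxirane in the warm, ammonium-salt-containing mixture are further risks. The fallback sets out from 19. Esterification with the saturated 2-[bis(2,2,2-trifluoroethoxy)phosphoryl]propanoic acid (DCC, DMAP), which has no alkene to isomerise, gives tris(phosphonopropionate) F4. A threefold Still–Gennari olefination with acetaldehyde (KN(SiMe3)2, 18-crown-6, THF, −78 °C) builds the three (Z)-alkenes and arrives at 20.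

**Step 14.** The likely failure is diversion of the vinyl diazene intermediate into reduction or fragmentation pathways, giving low conversion to the alkene, and migration of the silyl group from the C1 to the C2 oxygen in the basic medium. The fallback sets out from 15. 1,1′-Thiocarbonyldiimidazole converts it into thiocarbonylimidazolide F5. Bu3SnH and AIBN in toluene generate the C4 radical, which opens the adjacent oxirane (Barton–McCombie-type fragmentation of an oxiranylcarbinyl radical) to the allyloxy radical and, after hydrogen transfer, 17, bypassing 16.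

**Step 8.** The likely failure is migration of the diene double bonds under palladium hydride catalysis toward an aromatic ring, since C6–H is doubly allylic, or incomplete reduction. The fallback sets out from 7. Condensation with p-toluenesulfonylhydrazide gives tosylhydrazone F6. Excess LiN(iPr)2 in THF effects a Shapiro-type α′-deprotonation with loss of sulfinate and N2, giving 10 without any transition metal.

**Step 2.** The likely failure is sluggish displacement of the chloride, together with base-induced migration of C7=C14 into conjugation (which would erase C6) or oligomerisation of the α-methylene aldehyde. The fallback sets out from 2. Displacement with KOAc in DMF gives allylic acetate F7. Methanolysis (K2CO3, MeOH) gives allylic alcohol F8, and MnO2 in CH2Cl2 oxidises it to 3.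

## Further compounds

F1 | step 9 | α′-hydroxy enone, C2=O, C3(Me)=C4, C1 β-OH (1S,6S,8S,10R) | C=C([C@H](C[C@H]1OC1(C)C)O[Si](C)(C)C(C)(C)C)[C@@H]1CC=C(C)C(=O)[C@H]1O
F2 | step 9 | silyl ether of F1, C1 β-silyloxy (1S,6S,8S,10R) | C=C([C@H](C[C@H]1OC1(C)C)O[Si](C)(C)C(C)(C)C)[C@@H]1CC=C(C)C(=O)[C@H]1O[Si](C)(C)C(C)(C)C
F3 | step 10 | cis-enediol, C1 β-OH, C4 β-OH, C2=C3(Me) (1R,4R,6S,8S,10R) | C=C([C@H](C[C@H]1OC1(C)C)O[Si](C)(C)C(C)(C)C)[C@@H]1C[C@@H](O)C(C)=C[C@H]1O
F4 | step 17 | tris(phosphonopropionate) of 19, 2-[bis(2,2,2-trifluoroethoxy)phosphoryl]propanoate at C1, C2 and C8 (α-carbons of the esters unspecified) | C=C([C@H](C[C@H]1OC1(C)C)OC(=O)C(C)P(=O)(OCC(F)(F)F)OCC(F)(F)F)[C@@H]1C[C@@H]2O[C@]2(C)[C@H](OC(=O)C(C)P(=O)(OCC(F)(F)F)OCC(F)(F)F)[C@H]1OC(=O)C(C)P(=O)(OCC(F)(F)F)OCC(F)(F)F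
F5 | step 14 | C4 O-thiocarbonylimidazolide of 15 | C=C([C@H](C[C@H]1OC1(C)C)O[Si](C)(C)C(C)(C)C)[C@@H]1C[C@H](OC(=S)n2ccnc2)[C@]2(C)O[C@@H]2[C@H]1O[Si](C)(C)C(C)(C)C
F6 | step 8 | tosylhydrazone of 7 at C2 (C=N geometry unspecified) | C=C([C@H](C[C@H]1OC1(C)C)O[Si](C)(C)C(C)(C)C)[C@@H]1CC=C(C)C(=NNS(=O)(=O)c2ccc(C)cc2)C1
F7 | step 2 | allylic acetate, 2-[(1R)-4-methyl-5-oxocyclohex-3-en-1-yl]prop-2-en-1-yl acetate | C=C(COC(C)=O)[C@@H]1CC=C(C)C(=O)C1
F8 | step 2 | allylic alcohol, (5R)-5-(3-hydroxyprop-1-en-2-yl)-2-methylcyclohex-2-en-1-one | C=C(CO)[C@@H]1CC=C(C)C(=O)C1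
A1 | alternative 1 | δ-lactone, 6-ethenyl-6-methyl-4,5-bis(tert-butyldimethylsilyloxy)oxan-2-one, vinyl cis to the 4-silyloxy and trans to the 5-silyloxy group | O=C1C[C@H](O[Si](C)(C)C(C)(C)C)[C@@H](O[Si](C)(C)C(C)(C)C)[C@](C)(C=C)O1
A2 | alternative 1 | 5,6-bis(tert-butyldimethylsilyloxy)-4-methylcyclohex-3-ene-1-carboxylic acid | OC(=O)[C@@H]1CC=C(C)[C@H](O[Si](C)(C)C(C)(C)C)[C@H]1O[Si](C)(C)C(C)(C)C
A3 | alternative 2 | open-chain C4 diphenylsulfonium triflate with C3 methyl ketone and silyloxy groups at C1, C2 and C8 | C=C([C@H](CC=C(C)C)O[Si](C)(C)C(C)(C)C)[C@H](CC[S+](c1ccccc1)c1ccccc1)[C@H](O[Si](C)(C)C(C)(C)C)[C@@H](O[Si](C)(C)C(C)(C)C)C(C)=O.[O-]S(=O)(=O)C(F)(F)F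
A4 | alternative 2 | tris-silylated C3/C4 epoxycyclohexane with the prenyl side chain | C=C([C@H](CC=C(C)C)O[Si](C)(C)C(C)(C)C)[C@@H]1C[C@@H]2O[C@]2(C)[C@H](O[Si](C)(C)C(C)(C)C)[C@H]1O[Si](C)(C)C(C)(C)C
A5 | alternative 3 | open-chain C2 aldehyde with (Z)-alkenyl iodide at C3 and silyloxy groups at C1 and C8 | C=C([C@H](CC=C(C)C)O[Si](C)(C)C(C)(C)C)[C@H](C/C=C(/C)I)[C@H](O[Si](C)(C)C(C)(C)C)C=O
A6 | alternative 3 | cyclohexenol with free C2 α-hydroxyl, C1 β-silyloxy and C8 silyloxy groups, prenyl side chain | C=C([C@H](CC=C(C)C)O[Si](C)(C)C(C)(C)C)[C@@H]1CC=C(C)[C@H](O)[C@H]1O[Si](C)(C)C(C)(C)C
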